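**Retrosynthetic overview**

1. The target is read in eudesmane numbering (C1–C10 ring carbons, C14 on C10, C15 on C4, C11–C13 on C7). The ether oxygen that bridges C5 and C10 across the ten-membered carbocycle (two fused oxepanes, an 11-oxabicyclo[4.4.1]undecane) is taken as a former C5–C10 decalin bond. C10 (quaternary, methyl-bearing, next to oxygenated C9) is then the α-carbon of a C9 ketone enolate and C1 is a plain methylene, so ring closure at C10–C1 becomes a six-membered enolate alkylation. This is the feature that makes the key step possible.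
2. Disconnections: C9 isovalerate and C11=C13 (last) ⇒ C5–O–C10 ether by Criegee oxygen insertion into the C5–C10 bond of a C5 hydroperoxide (retention at C10), then ionic reduction at C5 ⇒ Δ4 octalin ⇒ cis-decalone ⇒ C10–C1 bond (key) and C5–C4 bond on a carvone-derived enone.
3. (S)-Carvone supplies C5–C10, C14, the C7 stereocentre and C11–C13. C7 relays to C5 (trans conjugate addition) and C5 to C10 (cis ring closure). The C8 and C9 oxygens come from the C9 ketone; C4 is set next to the C5 hydroperoxide.
4. Ring order: ring B (carvone) → carbocyclic ring A (key step) → γ-lactone → the temporary C5–C10 bond is cut by oxygen insertion, turning the decalin into the ten-membered ring with its two oxepanes → α-methylene lactone and ester.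

Key step: step 5

Remark on the chemistry: C11 is formed without control in step 1 and is carried as an inconsequential epimer mixture (left unspecified in the SMILES) until it becomes sp2 in step 13. α/β descriptors refer to the usual eudesmane drawing, with the C10 methyl β.

**Route**

Step 1
Reactants: 1 (S)-carvone
Product: 2 (5S)-5-(1-hydroxypropan-2-yl)-2-methylcyclohex-2-en-1-ol (epimers at the carbinol carbon and at C11)
Conditions: 9-BBN (2.5 equiv), THF, 0 → 25 °C; then NaOH, H2O2, 0 °C
Reagents that add atoms: hydrogen peroxide, OO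
Why: 9-BBN reduces the enone carbonyl in 1,2-fashion and hydroborates the 1,1-disubstituted isopropenyl group anti-Markovnikov while sparing the trisubstituted ring alkene, so hydroboration–oxidation should give the diol; the two new centres need no control because both are erased later.

Step 2
Reactants: 2 (5S)-5-(1-hydroxypropan-2-yl)-2-methylcyclohex-2-en-1-ol
Product: 3 2-[(1S)-4-methyl-5-oxocyclohex-3-en-1-yl]propanoic acid (C11 epimers)
Conditions: CrO3, H2SO4, acetone/H2O, 0 °C
Reagents that add atoms: water, O
Why: Jones oxidation should return the allylic alcohol to the enone and take the primary alcohol, through the aldehyde hydrate, to the acid in one operation without touching the C7 stereocentre.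

Step 3
Reactants: 3 2-[(1S)-4-methyl-5-oxocyclohex-3-en-1-yl]propanoic acid
Product: 4 methyl 2-[(1S)-4-methyl-5-oxocyclohex-3-en-1-yl]propanoate (C11 epimers)
Conditions: MeI, K2CO3, DMF, 25 °C
Reagents that add atoms: iodomethane, CI
Why: SN2 O-alkylation of the carboxylate gives an ester that is inert to the organocopper chemistry of step 5 and later closes the lactone by itself.

Step 4
Reactants: 5 5-chloropent-1-yne
Product: 6 2-bromo-5-chloropent-1-ene
Conditions: B-bromo-9-BBN, CH2Cl2, 0 → 25 °C; then AcOH
Reagents that add atoms: B-bromo-9-borabicyclo[3.3.1]nonane, BrB1C2CCCC1CCC2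
Why: syn-bromoboration of the terminal alkyne places bromine on the internal carbon, and protodeboronation with acetic acid should leave the 2-bromo-1-alkene (haloboration–protonolysis) with the primary chloride untouched.

Step 5
Reactants: 4 methyl 2-[(1S)-4-methyl-5-oxocyclohex-3-en-1-yl]propanoate; 6 2-bromo-5-chloropent-1-ene
Product: 9 methyl 9-oxo-5βH-eudesm-4(15)-en-12-oate (cis-fused decalone; 10β-methyl; 7β side chain), via alkenyl Grignard reagent 7 (not isolated), via bromomagnesium enolate 8 (not isolated)
Conditions: Mg, THF, 40 °C (6 → 7); CuBr·SMe2 (10 mol%), 4, THF, −78 → −30 °C; then HMPA, 60 °C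
Reagents that add atoms: none
Why: Copper-catalysed conjugate addition of Grignard reagent 7 to enone 4 gives the C9/C10 bromomagnesium enolate 8 regiospecifically, and after addition of HMPA and warming this enolate should be C-alkylated by its own primary chloride to form the C10–C1 bond. The closest known reaction type is the methylenecyclohexane annulation of cyclic enones with 5-chloropent-1-en-2-yl copper reagents (conjugate addition, then cycloalkylation of the chloro ketone), run here without isolating the chloro ketone. Ring A closes in the 6-(enolexo)-exo-tet mode. C5 is set by attack anti to the C7 substituent, as with carvone itself; the quaternary C10 is set by the tether, because the chain on C5 can reach the adjacent enolate carbon only on its own face under perpendicular attack, so the decalin is cis-fused and the C10 methyl ends cis to the C7 side chain, which is the relationship the target keeps after the C5–C10 bond is replaced by oxygen. The step needs C- over O-alkylation and C10 over C8 alkylation: O-alkylation would require an eight-membered ring and C8 cannot reach the chloride, so even an equilibrated enolate can only give the fused six-membered ring, and the ester and the alkyl chloride are inert at the conjugate-addition temperature.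

Step 6
Reactants: 9 methyl 9-oxo-5βH-eudesm-4(15)-en-12-oate
Product: 10 methyl 9-oxoeudesm-4-en-12-oate (10β-methyl; 7β side chain)
Conditions: TsOH·H2O (10 mol%), PhH, 80 °C
Reagents that add atoms: none
Why: acid-catalysed alkene isomerisation through the tertiary C4 cation should move the exocyclic double bond into the tetrasubstituted Δ4 position, the thermodynamic sink that also relieves the cis ring fusion; no stereocentre is formed and C5, its relay work done, becomes trigonal.

Step 7
Reactants: 10 methyl 9-oxoeudesm-4-en-12-oate
Product: 12 9-oxoeudesm-4-en-8α,12-olide (trans-fused γ-lactone; 7α-H; 8β-H), via hydroxy ketone ester 11 (not isolated)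
Conditions: KN(SiMe3)2, THF, −78 °C; 2-(phenylsulfonyl)-3-phenyloxaziridine, −78 °C; AcOH quench; then camphorsulfonic acid (cat.), PhMe, 60 °C
Reagents that add atoms: 2-(phenylsulfonyl)-3-phenyloxaziridine, O=S(=O)(c1ccccc1)N1OC1c1ccccc1
Why: C8 is the only enolisable position of the C9 ketone, and Davis oxidation of the potassium enolate should deliver oxygen to the α face, away from the axial C10 methyl and trans to the equatorial C7 side chain (also the more stable equatorial ketol), after which the 8α-hydroxy ester lactonises under acid to the trans-fused lactone.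

Step 8
Reactants: 12 9-oxoeudesm-4-en-8α,12-olide
Product: 13 9β-hydroxyeudesm-4-en-8α,12-olide
Conditions: NaBH4, MeOH/CH2Cl2, −40 → −20 °C
Reagents that add atoms: none
Why: borohydride reduction of the neopentyl ketone by axial attack on the α face (the β side is screened by the adjacent axial C10 methyl) should give the equatorial 9β-alcohol, trans to the 8α-oxygen, without opening the lactone.

Step 9
Reactants: 13 9β-hydroxyeudesm-4-en-8α,12-olide
Product: 14 9β-(tert-butyldimethylsilyloxy)eudesm-4-en-8α,12-olide
Conditions: TBSOTf, 2,6-lutidine, CH2Cl2, 0 °C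
Reagents that add atoms: tert-butyldimethylsilyl trifluoromethanesulfonate, CC(C)(C)[Si](C)(C)OS(=O)(=O)C(F)(F)F
Why: silylation with the silyl triflate overcomes the hindrance of the neopentyl alcohol and gives an ether that survives the peroxide chemistry, lowers the migratory aptitude of C10 less than an ester would, and is not enolisable in step 13.

Step 10
Reactants: 14 9β-(tert-butyldimethylsilyloxy)eudesm-4-en-8α,12-olide
Product: 15 5α-hydroperoxy-9β-(tert-butyldimethylsilyloxy)eudesm-4(15)-en-8α,12-olide
Conditions: O2, tetraphenylporphyrin (cat.), visible light, CH2Cl2, −20 °C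
Reagents that add atoms: dioxygen, O=O
Why: the Schenck ene reaction of singlet oxygen with the tetrasubstituted alkene should occur on the α face (anti to the C10 methyl and the 9β-silyloxy group) with oxygen bonding to C5 and hydrogen taken from the C15 methyl, because on that face the C6 hydrogen is equatorial and badly aligned; this sets the tertiary C5 hydroperoxide and leaves an exocyclic alkene.

Step 11
Reactants: 15 5α-hydroperoxy-9β-(tert-butyldimethylsilyloxy)eudesm-4(15)-en-8α,12-olide
Product: 16 5α-hydroperoxy-9β-(tert-butyldimethylsilyloxy)-4αH-eudesman-8α,12-olide (4β-methyl)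
Conditions: KO2CN=NCO2K, AcOH, MeOH/CH2Cl2, 0 °C
Reagents that add atoms: none
Why: diimide reduces unhindered C=C bonds by concerted syn transfer of H2 and leaves O–O bonds intact, and it should add to the exocyclic methylene from the α face because the β face is blocked by the syn-axial C10 methyl, placing hydrogen at C4α and the methyl group 4β.

Step 12
Reactants: 16 5α-hydroperoxy-9β-(tert-butyldimethylsilyloxy)-4αH-eudesman-8α,12-olide
Product: 19 9-O-TBS-11,13-dihydro-desisovaleryl target (5,10-epoxy-5,10-secoeudesman-8,12-olide; C5–H; α-methyl lactone), via pertrifluoroacetate 17 (not isolated), via bridgehead trifluoroacetate 18 (not isolated)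
Conditions: (CF3CO)2O, CH2Cl2, −20 → 0 °C; then Et3SiH, TMSOTf (20 mol%), −78 → −30 °C
Reagents that add atoms: none
Why: in this Criegee rearrangement O-acylation turns the peroxide into a leaving group and the best migrating group on C5, the tertiary C10, shifts from carbon to oxygen with retention of configuration to give the C5 oxocarbenium ion, which collapses to the bridgehead trifluoroacetate; ionic hydrogenation then replaces the acyloxy group by hydride on the only exposed face of the bridgehead, which fixes C5.

Step 13
Reactants: 19 9-O-TBS-11,13-dihydro-desisovaleryl target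
Product: 21 9-O-TBS-desisovaleryl target (α-methylene lactone), via selenide 20 (not isolated)
Conditions: LiN(i-Pr)2, THF, −78 °C; PhSeBr; then H2O2 (30%), pyridine, CH2Cl2, 0 → 25 °C
Reagents that add atoms: none
Why: selenenylation of the lactone enolate (the only acidic C–H left) followed by selenoxide syn-elimination should give the exocyclic α-methylene lactone, the usual outcome for trans-fused α-methyl butyrolactones where the C7 hydrogen is not syn to selenium; the C11 centre disappears.

Step 14
Reactants: 21 9-O-TBS-desisovaleryl target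
Product: 22 desisovaleryl target (free 9-hydroxyl)
Conditions: HF·pyridine, THF, 0 → 25 °C
Reagents that add atoms: none
Why: fluoride desilylation under mildly acidic conditions frees the 9-hydroxyl without conjugate addition to the α-methylene lactone or opening of the bridged ether.

Step 15
Reactants: 22 desisovaleryl target
Product: 23 CNP0274454.1
Conditions: 3-methylbutanoyl chloride, pyridine, DMAP (cat.), CH2Cl2, 0 → 25 °C
Reagents that add atoms: 3-methylbutanoyl chloride, CC(C)CC(=O)Cl
Why: DMAP-catalysed acylation of the secondary alcohol installs the isovalerate with retention at C9.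

**Compound list**

1 | (S)-carvone, (5S)-2-methyl-5-(prop-1-en-2-yl)cyclohex-2-en-1-one | CC(=C)[C@H]1CC=C(C)C(=O)C1 | starting material
2 | (5S)-5-(1-hydroxypropan-2-yl)-2-methylcyclohex-2-en-1-ol (epimers at C1 and C11) | OCC(C)[C@H]1CC=C(C)C(O)C1 | intermediate
3 | 2-[(1S)-4-methyl-5-oxocyclohex-3-en-1-yl]propanoic acid | OC(=O)C(C)[C@H]1CC=C(C)C(=O)C1 | intermediate
4 | methyl 2-[(1S)-4-methyl-5-oxocyclohex-3-en-1-yl]propanoate | COC(=O)C(C)[C@H]1CC=C(C)C(=O)C1 | intermediate
5 | 5-chloropent-1-yne | C#CCCCCl | starting material
6 | 2-bromo-5-chloropent-1-ene | C=C(Br)CCCCl | intermediate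
7 | (5-chloropent-1-en-2-yl)magnesium bromide | C=C([Mg]Br)CCCCl | intermediate
8 | bromomagnesium C9/C10 enolate of the conjugate adduct (chain on C5 trans to the C7 side chain) | COC(=O)C(C)[C@H]1C[C@H](C(=C)CCCCl)C(C)=C(O[Mg]Br)C1 | intermediate
9 | methyl 9-oxo-5βH-eudesm-4(15)-en-12-oate (cis-fused, 10β-methyl, 7β side chain) | COC(=O)C(C)[C@H]1C[C@@H]2C(=C)CCC[C@]2(C)C(=O)C1 | intermediate
10 | methyl 9-oxoeudesm-4-en-12-oate | COC(=O)C(C)[C@H]1CC2=C(C)CCC[C@]2(C)C(=O)C1 | intermediate
11 | methyl 8α-hydroxy-9-oxoeudesm-4-en-12-oate | COC(=O)C(C)[C@H]1CC2=C(C)CCC[C@]2(C)C(=O)[C@@H]1O | intermediate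
12 | 9-oxoeudesm-4-en-8α,12-olide (trans-fused lactone) | CC1C(=O)O[C@@H]2[C@@H]1CC3=C(C)CCC[C@]3(C)C2=O | intermediate
13 | 9β-hydroxyeudesm-4-en-8α,12-olide | CC1C(=O)O[C@@H]2[C@@H]1CC3=C(C)CCC[C@]3(C)[C@H]2O | intermediate
14 | 9β-(tert-butyldimethylsilyloxy)eudesm-4-en-8α,12-olide | CC1C(=O)O[C@@H]2[C@@H]1CC3=C(C)CCC[C@]3(C)[C@H]2O[Si](C)(C)C(C)(C)C | intermediate
15 | 5α-hydroperoxy-9β-(tert-butyldimethylsilyloxy)eudesm-4(15)-en-8α,12-olide | CC1C(=O)O[C@@H]2[C@@H]1C[C@@]3(OO)C(=C)CCC[C@]3(C)[C@H]2O[Si](C)(C)C(C)(C)C | intermediate
16 | 5α-hydroperoxy-4β-methyl-9β-(tert-butyldimethylsilyloxy)eudesman-8α,12-olide | CC1C(=O)O[C@@H]2[C@@H]1C[C@@]3(OO)[C@@H](C)CCC[C@]3(C)[C@H]2O[Si](C)(C)C(C)(C)C | intermediate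
17 | C5 peroxy trifluoroacetate of 16 | CC1C(=O)O[C@@H]2[C@@H]1C[C@@]3(OOC(=O)C(F)(F)F)[C@@H](C)CCC[C@]3(C)[C@H]2O[Si](C)(C)C(C)(C)C | intermediate
18 | 5-trifluoroacetoxy-5,10-epoxy-5,10-secoeudesman-8,12-olide 9-TBS ether (bridgehead ketal ester) | CC1C(=O)O[C@@H]2[C@@H]1C[C@@]1(OC(=O)C(F)(F)F)O[C@](C)(CCC[C@@H]1C)[C@H]2O[Si](C)(C)C(C)(C)C | intermediate
19 | 9-O-TBS-11,13-dihydro-desisovaleryl target (5,10-epoxy-5,10-secoeudesman-8,12-olide) | CC1C(=O)O[C@@H]2[C@@H]1C[C@H]1O[C@](C)(CCC[C@@H]1C)[C@H]2O[Si](C)(C)C(C)(C)C | intermediate
20 | 11-phenylselanyl derivative of 19 | CC1([Se]c3ccccc3)C(=O)O[C@@H]2[C@@H]1C[C@H]1O[C@](C)(CCC[C@@H]1C)[C@H]2O[Si](C)(C)C(C)(C)C | intermediate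
21 | 9-O-TBS-desisovaleryl target (α-methylene lactone) | C=C1C(=O)O[C@@H]2[C@@H]1C[C@H]1O[C@](C)(CCC[C@@H]1C)[C@H]2O[Si](C)(C)C(C)(C)C | intermediate
22 | desisovaleryl target (9-hydroxy compound) | C=C1C(=O)O[C@@H]2[C@@H]1C[C@H]1O[C@](C)(CCC[C@@H]1C)[C@H]2O | intermediate
23 | CNP0274454.1 | C=C1C(=O)O[C@@H]2[C@@H]1C[C@H]1O[C@](C)(CCC[C@@H]1C)[C@H]2OC(=O)CC(C)C | target

**Step count and risks**

Total step count: 15. Longest linear sequence: 14 (steps 1–3 and 5–15 from (S)-carvone).

Steps most likely to fail:

Step 5. The magnesium enolate may alkylate the unactivated chloride too slowly, so that proton transfer, enolate decomposition or intermolecular reactions win over ring closure. Fallback, setting out from 4 and 6: the copper-catalysed conjugate addition of 7 is run in the presence of Me3SiCl and the trimethylsilyl enol ether F1 is isolated. Anhydrous benzyltrimethylammonium fluoride in THF over molecular sieves then unmasks a metal-free ammonium enolate regiospecifically at C10, which should cyclise onto the chloride at room temperature and return to 9.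

Step 10 (step 11 depends on it). Hydrogen abstraction in the ene reaction may go to the ring (endocyclic Δ3 hydroperoxide, or oxygen at C4 with a C6 hydrogen), and face selectivity in the ene or diimide step may be poor. Fallback, setting out from 14:
- mCPBA should epoxidise the tetrasubstituted alkene on the α face to the 4α,5α-epoxide F2.
- Diethylaluminium 2,2,6,6-tetramethylpiperidide, Et2Al(tmp), in toluene at 0 °C should isomerise it, by removal of a C15 methyl proton, to the 5α-hydroxy-4(15)-ene F3.
- Hydroxyl-directed hydrogenation with [Ir(cod)(PCy3)(py)]PF6 and H2 delivers hydrogen syn to the 5α-hydroxyl and should give the 4β-methyl tertiary alcohol F4.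
- SOCl2 in pyridine should eliminate anti toward C6 (only H6β is antiperiplanar to the axial 5α-oxygen) to the Δ5 alkene F5.
- Mukaiyama–Isayama hydroperoxysilylation (Co(thd)2 [cobalt bis(2,2,6,6-tetramethylheptane-3,5-dionate)], O2, Et3SiH) places oxygen at the tertiary C5 and gives the triethylsilyl peroxide F6.
- K2CO3 in MeOH removes the silyl group and the route is rejoined at 16.

Step 12. C4 or C6 may migrate in competition with C10 during the rearrangement, or the strained bridgehead oxocarbenium ion may fail to form or be reduced. Fallback, setting out from 16: FeSO4 and Cu(OAc)2 in MeOH convert the hydroperoxide by one-electron reduction into the C5 alkoxy radical, β-scission of the C5–C10 bond gives the tertiary C10 radical, and Cu(OAc)2 oxidises it to the alkene, giving the ten-membered 5-oxo-5,10-seco-1(10)-ene F7 (a C10 exocyclic methylene isomer would converge in what follows). NaBH4 reduces the ketone to the C5 alcohol F8. Transannular alkoxymercuration–demercuration (Hg(OCOCF3)2, then NaBH4/NaOH) closes the C5–O–C10 ether with Markovnikov attack at C10, rejoining the route at 19. In this fallback the configuration at C10 is no longer carried by retention but depends on hydride face selectivity at the ten-membered ketone and on the alkene face in the transannular closure.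

Further compounds
F1 | step 5 | trimethylsilyl enol ether of the conjugate adduct | COC(=O)C(C)[C@H]1C[C@H](C(=C)CCCCl)C(C)=C(O[Si](C)(C)C)C1
F2 | step 10 | 4α,5α-epoxy-9β-(tert-butyldimethylsilyloxy)eudesman-8α,12-olide | CC1C(=O)O[C@@H]2[C@@H]1C[C@@]34O[C@]3(C)CCC[C@]4(C)[C@H]2O[Si](C)(C)C(C)(C)C
F3 | step 10 | 5α-hydroxy-9β-(tert-butyldimethylsilyloxy)eudesm-4(15)-en-8α,12-olide | CC1C(=O)O[C@@H]2[C@@H]1C[C@@]3(O)C(=C)CCC[C@]3(C)[C@H]2O[Si](C)(C)C(C)(C)C
F4 | step 10 | 5α-hydroxy-4β-methyl-9β-(tert-butyldimethylsilyloxy)eudesman-8α,12-olide | CC1C(=O)O[C@@H]2[C@@H]1C[C@@]3(O)[C@@H](C)CCC[C@]3(C)[C@H]2O[Si](C)(C)C(C)(C)C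
F5 | step 10 | 4β-methyl-9β-(tert-butyldimethylsilyloxy)eudesm-5-en-8α,12-olide | CC1C(=O)O[C@@H]2[C@@H]1C=C3[C@@H](C)CCC[C@]3(C)[C@H]2O[Si](C)(C)C(C)(C)C
F6 | step 10 | 5α-(triethylsilylperoxy)-4β-methyl-9β-(tert-butyldimethylsilyloxy)eudesman-8α,12-olide | CC1C(=O)O[C@@H]2[C@@H]1C[C@@]3(OO[Si](CC)(CC)CC)[C@@H](C)CCC[C@]3(C)[C@H]2O[Si](C)(C)C(C)(C)C
F7 | step 12 | (E)-5-oxo-9-(tert-butyldimethylsilyloxy)-5,10-secoeudesm-1(10)-en-8,12-olide | CC1C(=O)O[C@@H]2[C@@H]1CC(=O)[C@@H](C)CC/C=C(\C)[C@H]2O[Si](C)(C)C(C)(C)C
F8 | step 12 | (E)-5-hydroxy-9-(tert-butyldimethylsilyloxy)-5,10-secoeudesm-1(10)-en-8,12-olide | CC1C(=O)O[C@@H]2[C@@H]1C[C@@H](O)[C@@H](C)CC/C=C(\C)[C@H]2O[Si](C)(C)C(C)(C)C
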